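## Retrosynthetic overview

1. Spiculoic acid B is traced to its methyl ester, which is cleaved last. Indene numbering is used: C1 = CHMe, C2=C3 with ethyl on C3, C3a/C7a = ring fusion, C4 = C(Me)CO2H, C5 = C(Et)(styryl), C6=C7 with ethyl on C7.
2. Enabling feature: the only double bond of the five-membered ring, C2=C3, lies between two sp3 CH carbons (C1 and C3a) and carries no heteroatom. It is therefore a Ramberg–Bäcklund retron: an SO2 group inserted between C2 and C3 turns the cyclopentene into a six-membered thiane 1,1-dioxide (C3a–C3–SO2–C2–C1–C7a).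
3. The thiane dioxide and the cyclohexene (C6=C7) are opened together by one retro-Diels–Alder cut (C4–C5 and C3a–C7a). This leads to an acyclic sulfone with an E-enoate dienophile, an E,E-diene and a four-atom C–SO2–C–C tether. The sulfur-bearing carbon (future C3) is a temporary stereocentre that, together with C1, steers the cycloaddition.
4. The sulfone comes from the sulfide, made by S-alkylation of a thioacetate (from methyl (R)-2-hydroxybutanoate; Wittig, Mitsunobu inversion) with a trienyl iodide (from methyl (R)-3-hydroxy-2-methylpropanoate; two Wittig and one Horner–Wadsworth–Emmons olefination).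
5. Ring order: the cyclohexene and the six-membered sulfone ring close together in the cycloaddition; the sulfone ring is then contracted to the cyclopentene in the same flask.

Key step: step 15

Remark: the drawn enantiomer is (1R,3aR,4R,5S,7aS) in indene numbering; both enantiomers of the two chiral-pool hydroxy esters are taken as commercial.

## Route

Step 1
Reactants: 1 propyltriphenylphosphonium bromide; 2 ethyl formate
Product: 4 2-(triphenylphosphoranylidene)butanal, via propylidene ylide 3 (not isolated)
Conditions: KOt-Bu, THF, 0 °C; then 2, 0 °C → rt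
Reagents that add atoms: none
Why: Deprotonation gives the non-stabilised ylide, whose C-formylation by the formate ester (acylation of a phosphorus ylide) and loss of the second proton to the liberated ethoxide should give the formyl-stabilised Wittig reagent; no stereocentre is formed.

Step 2
Reactants: 5 methyl (R)-3-hydroxy-2-methylpropanoate
Product: 6 methyl (R)-3-[(tert-butyldimethylsilyl)oxy]-2-methylpropanoate
Conditions: TBSCl, imidazole, DMF, rt
Reagents that add atoms: tert-butyldimethylsilyl chloride, CC(C)(C)[Si](C)(C)Cl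
Why: Imidazole-promoted silylation (silyl ether protection) of the primary alcohol should leave the α-stereocentre of the ester untouched.

Step 3
Reactants: 6 methyl (R)-3-[(tert-butyldimethylsilyl)oxy]-2-methylpropanoate
Product: 7 (R)-3-[(tert-butyldimethylsilyl)oxy]-2-methylpropanal
Conditions: i-Bu2AlH, CH2Cl2, −78 °C
Reagents that add atoms: none
Why: Partial ester reduction with i-Bu2AlH at −78 °C stops at the aluminium hemiacetal, which releases the aldehyde on work-up, and the cold non-basic conditions should preserve the α-stereocentre (the aldehyde is used at once).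

Step 4
Reactants: 7 (R)-3-[(tert-butyldimethylsilyl)oxy]-2-methylpropanal; 4 2-(triphenylphosphoranylidene)butanal
Product: 8 (2E,4S)-5-[(tert-butyldimethylsilyl)oxy]-2-ethyl-4-methylpent-2-enal
Conditions: PhMe, 90 °C
Reagents that add atoms: none
Why: Wittig olefination with a formyl-stabilised ylide is under thermodynamic control and should give the trisubstituted E-enal without touching the neighbouring stereocentre.

Step 5
Reactants: 8 (2E,4S)-5-[(tert-butyldimethylsilyl)oxy]-2-ethyl-4-methylpent-2-enal; 4 2-(triphenylphosphoranylidene)butanal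
Product: 9 (2E,4E,6S)-7-[(tert-butyldimethylsilyl)oxy]-2,4-diethyl-6-methylhepta-2,4-dienal
Conditions: PhMe, 110 °C
Reagents that add atoms: none
Why: A second Wittig olefination with the same stabilised ylide should homologate the enal to the (2E,4E)-dienal, again with E selectivity.

Step 6
Reactants: 9 (2E,4E,6S)-7-[(tert-butyldimethylsilyl)oxy]-2,4-diethyl-6-methylhepta-2,4-dienal; 10 diethyl benzylphosphonate
Product: 11 tert-butyl{[(2S,3E,5E,7E)-4,6-diethyl-2-methyl-8-phenylocta-3,5,7-trien-1-yl]oxy}dimethylsilane
Conditions: KOt-Bu, THF, 0 °C → rt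
Reagents that add atoms: none
Why: Horner–Wadsworth–Emmons olefination with the benzylic phosphonate anion should give the E-styryl double bond and complete the all-E triene.

Step 7
Reactants: 11 tert-butyl{[(2S,3E,5E,7E)-4,6-diethyl-2-methyl-8-phenylocta-3,5,7-trien-1-yl]oxy}dimethylsilane
Product: 12 (2S,3E,5E,7E)-4,6-diethyl-2-methyl-8-phenylocta-3,5,7-trien-1-ol
Conditions: Bu4NF, THF, 0 °C → rt
Reagents that add atoms: none
Why: Fluoride-induced cleavage of the silyl ether (desilylation) should free the primary alcohol under conditions that leave the triene alone.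

Step 8
Reactants: 12 (2S,3E,5E,7E)-4,6-diethyl-2-methyl-8-phenylocta-3,5,7-trien-1-ol
Product: 13 [(1E,3E,5E,7S)-3,5-diethyl-8-iodo-7-methylocta-1,3,5-trien-1-yl]benzene
Conditions: PPh3, I2, imidazole, CH2Cl2, 0 °C, dark
Reagents that add atoms: iodine, II
Why: Appel-type iodination should convert the primary alcohol into the iodide by SN2 displacement of the oxyphosphonium group, the neighbouring stereocentre not being involved.

Step 9
Reactants: 14 methyl (R)-2-hydroxybutanoate
Product: 15 methyl (R)-2-[(tert-butyldimethylsilyl)oxy]butanoate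
Conditions: TBSCl, imidazole, DMF, rt
Reagents that add atoms: tert-butyldimethylsilyl chloride, CC(C)(C)[Si](C)(C)Cl
Why: Silylation (silyl ether protection) of the secondary α-hydroxy ester should proceed without epimerisation.

Step 10
Reactants: 15 methyl (R)-2-[(tert-butyldimethylsilyl)oxy]butanoate; 16 methyl 2-(triphenylphosphoranylidene)propanoate
Product: 18 methyl (2E,4R)-4-[(tert-butyldimethylsilyl)oxy]-2-methylhex-2-enoate, via silyloxy aldehyde 17 (not isolated)
Conditions: i-Bu2AlH, CH2Cl2, −78 °C; MeOH; then 16, −78 °C → rt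
Reagents that add atoms: none
Why: Partial reduction with i-Bu2AlH gives the α-silyloxy aldehyde, which is trapped without isolation by the ester-stabilised ylide in an E-selective Wittig olefination, so that the labile aldehyde is never handled and the C4 stereocentre is carried over unchanged.

Step 11
Reactants: 18 methyl (2E,4R)-4-[(tert-butyldimethylsilyl)oxy]-2-methylhex-2-enoate
Product: 19 methyl (2E,4R)-4-hydroxy-2-methylhex-2-enoate
Conditions: HF·pyridine, THF, 0 °C → rt
Reagents that add atoms: none
Why: Fluoride-mediated desilylation should free the secondary alcohol, and the E geometry of the enoate prevents lactonisation of the γ-hydroxy ester.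

Step 12
Reactants: 19 methyl (2E,4R)-4-hydroxy-2-methylhex-2-enoate
Product: 20 methyl (2E,4S)-4-(acetylsulfanyl)-2-methylhex-2-enoate
Conditions: PPh3, DIAD, AcSH, THF, 0 °C
Reagents that add atoms: thioacetic acid, CC(=O)S
Why: In the Mitsunobu reaction thioacetate displaces the alkoxyphosphonium group by SN2 with inversion, which should set the (S) configuration of the temporary sulfur-bearing stereocentre; SN2' attack is disfavoured because it would have to occur at the fully substituted, ester-bearing carbon.

Step 13
Reactants: 20 methyl (2E,4S)-4-(acetylsulfanyl)-2-methylhex-2-enoate; 13 [(1E,3E,5E,7S)-3,5-diethyl-8-iodo-7-methylocta-1,3,5-trien-1-yl]benzene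
Product: 22 methyl (2E,4S)-4-{[(2S,3E,5E,7E)-4,6-diethyl-2-methyl-8-phenylocta-3,5,7-trien-1-yl]sulfanyl}-2-methylhex-2-enoate, via thiol 21 (not isolated)
Conditions: K2CO3, MeOH/THF (degassed), 0 °C → rt
Reagents that add atoms: none
Why: Methanolysis of the thioacetate liberates the thiolate, which should be alkylated in situ by the primary iodide (SN2 thioether formation); the C–S bond at the stereocentre is not broken and the stereocentre of the iodide is not involved.

Step 14
Reactants: 22 methyl (2E,4S)-4-{[(2S,3E,5E,7E)-4,6-diethyl-2-methyl-8-phenylocta-3,5,7-trien-1-yl]sulfanyl}-2-methylhex-2-enoate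
Product: 23 methyl (2E,4S)-4-{[(2S,3E,5E,7E)-4,6-diethyl-2-methyl-8-phenylocta-3,5,7-trien-1-yl]sulfonyl}-2-methylhex-2-enoate
Conditions: (NH4)6Mo7O24·4H2O (cat.), 30% aq. H2O2, EtOH, 0 °C → rt
Reagents that add atoms: hydrogen peroxide, OO
Why: Peroxomolybdate-catalysed sulfide oxidation transfers oxygen to sulfur much faster than to the enoate or the triene, so the sulfone should form chemoselectively with both stereocentres intact.

Step 15
Reactants: 23 methyl (2E,4S)-4-{[(2S,3E,5E,7E)-4,6-diethyl-2-methyl-8-phenylocta-3,5,7-trien-1-yl]sulfonyl}-2-methylhex-2-enoate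
Product: 27 methyl (1R,3aR,4R,5S,7aS)-3,5,7-triethyl-1,4-dimethyl-5-[(E)-2-phenylethenyl]-3a,4,5,7a-tetrahydro-1H-indene-4-carboxylate, via cycloadduct 24 (not isolated), via bromo sulfone 25 (not isolated), via episulfone 26 (not isolated)
Conditions: PhMe, BHT (cat.), 130 °C (sealed tube); then in the same flask t-BuOH, KOH/Al2O3, BrCl2C–CCl2Br, 0 °C → rt
Reagents that add atoms: none
Why: On heating, 23 should undergo a concerted suprafacial intramolecular Diels–Alder reaction that closes the cyclohexene by [4+2] addition of the E-enoate to the E,E-diene (bonds C4–C5 and C3a–C7a) and at the same time closes the six-membered sulfone ring as the tether ring, giving the trans-fused cycloadduct 24. KOH/Al2O3 and BrCl2C–CCl2Br then brominate a carbon next to sulfur (25), the carbanion at the other α-carbon closes the episulfone 26 by 3-exo-tet displacement of bromide, and cheletropic loss of SO2 contracts the thiane dioxide to the cyclopentene with the C2=C3 double bond (Ramberg–Bäcklund reaction). The closest known reaction types are thermal Diels–Alder reactions of trienes joined through sulfur-containing four-atom tethers and the Ramberg–Bäcklund contraction of thiane 1,1-dioxides to cyclopentenes with in situ halogenation. The quaternary centres C4 and C5 follow stereospecifically from the E geometry of enoate and diene, the trans ring fusion (C3a, C7a) from the ester-endo transition state, and the absolute sense from C1 (allylic 1,3-strain between its hydrogen and the ethyl group on the diene) reinforced by the temporary sulfur-bearing stereocentre (allylic 1,3-strain with the enoate methyl): only the trans-fused chair-like transition state has both tether substituents (methyl and ethyl) equatorial. The step needs site selectivity for the inner diene (secured by the tether length, since the styryl-containing diene would demand a larger ring) and endo and facial selectivity (secured by the two matched stereocentres); the contraction needs no regiocontrol because bromination at either α-carbon leads to the same alkene, whose cis geometry the ring enforces, and it erases the temporary stereocentre.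

Step 16
Reactants: 27 methyl (1R,3aR,4R,5S,7aS)-3,5,7-triethyl-1,4-dimethyl-5-[(E)-2-phenylethenyl]-3a,4,5,7a-tetrahydro-1H-indene-4-carboxylate
Product: 28 spiculoic acid B, (1R,3aR,4R,5S,7aS)-3,5,7-triethyl-1,4-dimethyl-5-[(E)-2-phenylethenyl]-3a,4,5,7a-tetrahydro-1H-indene-4-carboxylic acid
Conditions: NaSEt, DMF, 90 °C; then aq. HCl
Reagents that add atoms: none
Why: SN2 demethylation of the methyl ester by ethanethiolate (nucleophilic ester cleavage at the O-methyl carbon) avoids the acyl carbon shielded by two adjacent quaternary centres and should leave all stereocentres and double bonds untouched.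

## Compound list

1 | propyltriphenylphosphonium bromide | CCC[P+](c1ccccc1)(c1ccccc1)c1ccccc1.[Br-] | starting material
2 | ethyl formate | CCOC=O | starting material
3 | propylidenetriphenylphosphorane | CCC=P(c1ccccc1)(c1ccccc1)c1ccccc1 | intermediate
4 | 2-(triphenylphosphoranylidene)butanal | CCC(C=O)=P(c1ccccc1)(c1ccccc1)c1ccccc1 | intermediate
5 | methyl (R)-3-hydroxy-2-methylpropanoate | OC[C@@H](C)C(=O)OC | starting material
6 | methyl (R)-3-[(tert-butyldimethylsilyl)oxy]-2-methylpropanoate | CC(C)(C)[Si](C)(C)OC[C@@H](C)C(=O)OC | intermediate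
7 | (R)-3-[(tert-butyldimethylsilyl)oxy]-2-methylpropanal | CC(C)(C)[Si](C)(C)OC[C@@H](C)C=O | intermediate
8 | (2E,4S)-5-[(tert-butyldimethylsilyl)oxy]-2-ethyl-4-methylpent-2-enal | CC(C)(C)[Si](C)(C)OC[C@@H](C)/C=C(CC)/C=O | intermediate
9 | (2E,4E,6S)-7-[(tert-butyldimethylsilyl)oxy]-2,4-diethyl-6-methylhepta-2,4-dienal | CC(C)(C)[Si](C)(C)OC[C@@H](C)/C=C(CC)/C=C(CC)/C=O | intermediate
10 | diethyl benzylphosphonate | CCOP(=O)(Cc1ccccc1)OCC | starting material
11 | tert-butyl{[(2S,3E,5E,7E)-4,6-diethyl-2-methyl-8-phenylocta-3,5,7-trien-1-yl]oxy}dimethylsilane | CC(C)(C)[Si](C)(C)OC[C@@H](C)/C=C(CC)/C=C(CC)/C=C/c1ccccc1 | intermediate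
12 | (2S,3E,5E,7E)-4,6-diethyl-2-methyl-8-phenylocta-3,5,7-trien-1-ol | OC[C@@H](C)/C=C(CC)/C=C(CC)/C=C/c1ccccc1 | intermediate
13 | [(1E,3E,5E,7S)-3,5-diethyl-8-iodo-7-methylocta-1,3,5-trien-1-yl]benzene | IC[C@@H](C)/C=C(CC)/C=C(CC)/C=C/c1ccccc1 | intermediate
14 | methyl (R)-2-hydroxybutanoate | CC[C@@H](O)C(=O)OC | starting material
15 | methyl (R)-2-[(tert-butyldimethylsilyl)oxy]butanoate | CC[C@@H](O[Si](C)(C)C(C)(C)C)C(=O)OC | intermediate
16 | methyl 2-(triphenylphosphoranylidene)propanoate | COC(=O)C(C)=P(c1ccccc1)(c1ccccc1)c1ccccc1 | starting material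
17 | (R)-2-[(tert-butyldimethylsilyl)oxy]butanal | CC[C@@H](O[Si](C)(C)C(C)(C)C)C=O | intermediate
18 | methyl (2E,4R)-4-[(tert-butyldimethylsilyl)oxy]-2-methylhex-2-enoate | COC(=O)/C(C)=C/[C@@H](CC)O[Si](C)(C)C(C)(C)C | intermediate
19 | methyl (2E,4R)-4-hydroxy-2-methylhex-2-enoate | COC(=O)/C(C)=C/[C@@H](CC)O | intermediate
20 | methyl (2E,4S)-4-(acetylsulfanyl)-2-methylhex-2-enoate | COC(=O)/C(C)=C/[C@H](CC)SC(C)=O | intermediate
21 | methyl (2E,4S)-2-methyl-4-sulfanylhex-2-enoate | COC(=O)/C(C)=C/[C@H](CC)S | intermediate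
22 | methyl (2E,4S)-4-{[(2S,3E,5E,7E)-4,6-diethyl-2-methyl-8-phenylocta-3,5,7-trien-1-yl]sulfanyl}-2-methylhex-2-enoate | COC(=O)/C(C)=C/[C@H](CC)SC[C@@H](C)/C=C(CC)/C=C(CC)/C=C/c1ccccc1 | intermediate
23 | methyl (2E,4S)-4-{[(2S,3E,5E,7E)-4,6-diethyl-2-methyl-8-phenylocta-3,5,7-trien-1-yl]sulfonyl}-2-methylhex-2-enoate | COC(=O)/C(C)=C/[C@H](CC)S(=O)(=O)C[C@@H](C)/C=C(CC)/C=C(CC)/C=C/c1ccccc1 | intermediate
24 | methyl (1S,4S,4aS,7S,8R,8aS)-1,5,7-triethyl-4,8-dimethyl-7-[(E)-2-phenylethenyl]-3,4,4a,7,8,8a-hexahydro-1H-isothiochromene-8-carboxylate 2,2-dioxide (trans-fused cycloadduct) | CCC1=C[C@@](/C=C/c2ccccc2)(CC)[C@](C)(C(=O)OC)[C@H]2[C@H](CC)S(=O)(=O)C[C@@H](C)[C@H]12 | intermediate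
25 | 3-bromo derivative of 24 (bromine on the CH2 carbon next to sulfur, either epimer; other stereocentres as in 24) | CCC1=C[C@@](/C=C/c2ccccc2)(CC)[C@](C)(C(=O)OC)[C@H]2[C@H](CC)S(=O)(=O)C(Br)[C@@H](C)[C@H]12 | intermediate
26 | methyl 3,5,7-triethyl-1,4-dimethyl-5-[(E)-2-phenylethenyl]-2,3-epithio-2,3,3a,4,5,7a-hexahydro-1H-indene-4-carboxylate S,S-dioxide (C1, C3a, C4, C5, C7a as in 27; thiirane dioxide on either face) | CCC1=C[C@@](/C=C/c2ccccc2)(CC)[C@](C)(C(=O)OC)[C@H]2C3(CC)C(S3(=O)=O)[C@@H](C)[C@H]12 | intermediate
27 | methyl (1R,3aR,4R,5S,7aS)-3,5,7-triethyl-1,4-dimethyl-5-[(E)-2-phenylethenyl]-3a,4,5,7a-tetrahydro-1H-indene-4-carboxylate | CCC1=C[C@@](/C=C/c2ccccc2)(CC)[C@](C)(C(=O)OC)[C@H]2C(CC)=C[C@@H](C)[C@H]12 | intermediate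
28 | spiculoic acid B, (1R,3aR,4R,5S,7aS)-3,5,7-triethyl-1,4-dimethyl-5-[(E)-2-phenylethenyl]-3a,4,5,7a-tetrahydro-1H-indene-4-carboxylic acid | CCC1=C[C@@](/C=C/c2ccccc2)(CC)[C@](C)(C(=O)O)[C@H]2C(CC)=C[C@@H](C)[C@H]12 | target

## Step count and risks

Total step count: 16. Longest linear sequence: 11 steps (steps 2–8, then 13–16, from 5).

Steps most likely to fail:

1. **Step 15.** What may go wrong: the cycloaddition through the longer sulfonyl tether may be slow or insufficiently endo- and face-selective, the allylic sulfone may undergo thermal 1,3-sulfonyl migration before it cyclises, and the contraction may be incomplete on the unpurified cycloadduct. The fallback separates the two events and moves the cycloaddition to the sulfide oxidation level. It sets out from sulfide 22, which is cyclised thermally (PhMe, 120 °C) or with Me2AlCl (CH2Cl2, −20 °C) to the trans-fused bicyclic sulfide methyl (1S,4S,4aS,7S,8R,8aS)-1,5,7-triethyl-4,8-dimethyl-7-[(E)-2-phenylethenyl]-3,4,4a,7,8,8a-hexahydro-1H-isothiochromene-8-carboxylate F1. Oxidation of F1 with 2KHSO5·KHSO4·K2SO4 (MeOH/H2O, 0 °C) should give cycloadduct 24, now isolated and purified. The route is rejoined at 24, which is contracted to 27 with KOH/Al2O3 and BrCl2C–CCl2Br in a separate operation.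

2. **Step 14.** What may go wrong: competing epoxidation of the electron-rich triene, and loss of configuration at the sulfur-bearing carbon by reversible [2,3]-sigmatropic (Mislow–Evans) rearrangement of the intermediate allylic sulfoxide. The fallback avoids any oxidation at sulfur by bringing sulfur in at the sulfinate level. It sets out from iodide 13, which is alkylated with sodium 3-methoxy-3-oxopropane-1-sulfinate (DMSO, rt) to methyl 3-{[(2S,3E,5E,7E)-4,6-diethyl-2-methyl-8-phenylocta-3,5,7-trien-1-yl]sulfonyl}propanoate F2. NaOMe (MeOH/THF, rt) then releases, by retro-Michael cleavage, sodium (2S,3E,5E,7E)-4,6-diethyl-2-methyl-8-phenylocta-3,5,7-triene-1-sulfinate F3. Alcohol 19 is converted (MsCl, Et3N, CH2Cl2, −20 °C) into methyl (2E,4R)-2-methyl-4-[(methylsulfonyl)oxy]hex-2-enoate F4. S-Alkylation of F3 with F4 (DMF, rt; SN2 with inversion) should give sulfone 23, where the route is rejoined.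

3. **Step 4.** What may go wrong: partial epimerisation of the α-stereocentre of the aldehyde, or β-elimination of the silyloxy group, during the slow olefination at 90 °C. The fallback replaces the thermal Wittig reaction by a room-temperature Horner–Wadsworth–Emmons reaction followed by redox adjustment. It sets out from aldehyde 7, which reacts with triethyl 2-phosphonobutanoate (LiCl, DBU, MeCN, rt) to give ethyl (2E,4S)-5-[(tert-butyldimethylsilyl)oxy]-2-ethyl-4-methylpent-2-enoate F5. Reduction with i-Bu2AlH (CH2Cl2, −78 °C) should give (2E,4S)-5-[(tert-butyldimethylsilyl)oxy]-2-ethyl-4-methylpent-2-en-1-ol F6, and oxidation with MnO2 (CH2Cl2, rt) returns to enal 8.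

Further compounds
F1 | step 15 | methyl (1S,4S,4aS,7S,8R,8aS)-1,5,7-triethyl-4,8-dimethyl-7-[(E)-2-phenylethenyl]-3,4,4a,7,8,8a-hexahydro-1H-isothiochromene-8-carboxylate | CCC1=C[C@@](/C=C/c2ccccc2)(CC)[C@](C)(C(=O)OC)[C@H]2[C@H](CC)SC[C@@H](C)[C@H]12
F2 | step 14 | methyl 3-{[(2S,3E,5E,7E)-4,6-diethyl-2-methyl-8-phenylocta-3,5,7-trien-1-yl]sulfonyl}propanoate | COC(=O)CCS(=O)(=O)C[C@@H](C)/C=C(CC)/C=C(CC)/C=C/c1ccccc1
F3 | step 14 | sodium (2S,3E,5E,7E)-4,6-diethyl-2-methyl-8-phenylocta-3,5,7-triene-1-sulfinate | [Na+].[O-]S(=O)C[C@@H](C)/C=C(CC)/C=C(CC)/C=C/c1ccccc1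
F4 | step 14 | methyl (2E,4R)-2-methyl-4-[(methylsulfonyl)oxy]hex-2-enoate | COC(=O)/C(C)=C/[C@@H](CC)OS(C)(=O)=O
F5 | step 4 | ethyl (2E,4S)-5-[(tert-butyldimethylsilyl)oxy]-2-ethyl-4-methylpent-2-enoate | CC(C)(C)[Si](C)(C)OC[C@@H](C)/C=C(CC)/C(=O)OCC
F6 | step 4 | (2E,4S)-5-[(tert-butyldimethylsilyl)oxy]-2-ethyl-4-methylpent-2-en-1-ol | CC(C)(C)[Si](C)(C)OC[C@@H](C)/C=C(CC)/CO
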